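Target grew by 14.5 mM h⁻¹ in Thursday's run and 15.7 mM h⁻¹ in Wednesday's between 2.00 h and 4.00 h, although the two loadings differed, so I took their mean, 15.1 mM h⁻¹, as a fixed drain on open intermediate, zero order in it.

in all of them: gas 99 mM (held)
- Thursday's: substrate 0.10 M; run made earlier
- Wednesday's: substrate 0.15 M; run made earlier
- flask: substrate 0.20 M; time 20 h

| run | time / h | open intermediate / % | target / % | substrate / % |
|---|---|---|---|---|
| Thursday's | 1.00 | 32.6 | 1.0 | 64.5 |
| Thursday's | 2.00 | 46.8 | 11.0 | 42.2 |
| Thursday's | 4.00 | 43.6 | 40.0 | 17.5 |
| Thursday's | 10.0 | 0.9 | 96.6 | 2.0 |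
| Thursday's | 20.0 | 0 | 99.3 | 0.2 |
| Wednesday's | 1.00 | 33.9 | 1.4 | 66.2 |
| Wednesday's | 2.00 | 49.6 | 8.4 | 41.8 |
| Wednesday's | 4.00 | 53.2 | 29.4 | 17.6 |
| Wednesday's | 10.0 | 9.8 | 87.9 | 1.3 |
| Wednesday's | 20.0 | 0.3 | 99.7 | 0 |

(each reading ± 0.5 percentage points)

1. the best time, 20 h at the latest, for open intermediate
2. the amount of open intermediate, in percent of the substrate charged, at that time

- the numbers in the tables scatter by 0.5 percentage points (one standard deviation)
- at the start none of the gas is in solution

Thursday's substrate readings gave a first-order constant k of 0.435 h⁻¹. Open intermediate rises while its supply k[substrate] exceeds the drain, so for the flask at 0.20 M I reckoned 4.02 h for the crossing time, the moment at which the supply has fallen to the drain.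

The forecast gave 4 h (3.5 h to 4.6 h) and 60% (57% to 63%), on the ground that “In absolute terms, target forms at almost the same rate in both runs”.

The flask gave 59.8% at 3.86 h, inside both ranges.

    substrate → open intermediate (k = 0.430 h⁻¹)
    partner → second intermediate (k = 0.260 h⁻¹)
    open intermediate + second intermediate → target (k = 41.0 M⁻¹ h⁻¹)
    2 second intermediate → homo product (k = 0.830 M⁻¹ h⁻¹)
    gas ⇌ partner, rate k5*(csat - [partner]) (kL = 0.530 h⁻¹)

At 3.86 h in the flask, the turning of substrate into open intermediate ran at 16.3 mM h⁻¹ and that of partner into second intermediate at 16.5 mM h⁻¹, level with each other; this was above my drain of 15.1 mM h⁻¹, and the peak came earlier than the crossing time of 4.02 h. The neighbouring flask had the same charge but was read at 5.0 h, 0.980 h past the crossing time. There I reckoned a supply of 9.89 mM h⁻¹, less than the drain, and so expected a falling amount. That neighbouring flask held 57.7% of open intermediate at its reading, below the 59.8% it had reached earlier.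

All runs stem from a simulated flask from invented constants, noise included.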